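The data are calculated on assumed constants, noise included.

Slowness shows first in these flasks as a lag: none of the solid partner is in solution at the start, and the larch run reads 1% of target after 4.00 min.

| flask | starting material | solid partner | temperature | remark | time |
|---|---|---|---|---|---|
| larch | 0.024 M | 1.3 equiv | 30 °C | run made earlier |  |
| alder | 0.037 M | 1.3 equiv | 50 °C | run made earlier |  |
| autumn | 0.017 M | 1.30 equiv | 65 °C |  | 12 min |
| summer | 0.017 M | 1.30 equiv | 35 °C |  | 12 min |
| dusk | 0.017 M | 1.30 equiv | 50 °C |  | 12 min |

| run | time / min | target / % |
|---|---|---|
| larch | 4.00 | 1 |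
| larch | 12.0 | 6 |
| larch | 15.0 | 6 |
| larch | 30.0 | 19 |
| larch | 50.0 | 23 |
| larch | 60.0 | 19 |
| alder | 1.33 | 1 |
| alder | 4.00 | 11 |
| alder | 6.00 | 14 |
| alder | 10.0 | 23 |
| alder | 15.0 | 24 |
| alder | 20.0 | 18 |
| alder | 25.0 | 11 |

(readings scatter by 2 percentage points)

- solid, in amounts per volume of the solution: solid partner
- at the start none of the solid partner is in solution

- which flask leads in amount of target, in percent of the starting material charged ("all alike" within 1.5 percentage points) (autumn / summer / dusk / all alike)
- how much target is there at the end, in percent of the starting material charged: autumn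
- how much target is there at the end, in percent of the starting material charged: summer
- how much target is there at the end, in percent of the starting material charged: dusk

The bench rule treats the peak as a first-order clock, unchanged by concentration. The alder peak, read near 15.0 min at 50 °C, then carries over to dusk, and the asked 12 min is 0.800 of it. The rule's border is the charge, since dusk holds 0.459 of the alder charge, with the solid partner at 1.30 equiv in both.

The reckoning here therefore takes the other end, as a supposition, since the two runs differ in both temperature and charge. If a saturated solution passes the partner on at a steady rate, a charge lasts in proportion to its size, and the peak marks its end. Scaled by charge, the feed time in dusk is 6.89 min. Per unit of charge, the larch peak comes 5.14 times later than the alder peak. Spreading that factor evenly over the degrees gives 23.5 min for summer and 2.02 min for autumn.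

Dusk then stands at 1.74 on the fed fraction, the asked time divided by the feed time. Summer stands at 0.510 and autumn at 5.94. Alder read 14% at a fed fraction of 0.400 and 23% at 0.667, so summer falls between these two readings on the rise. Alder's last reading, 11%, stands at 1.67, and dusk lies just beyond it. The reckoning here therefore puts summer ahead of dusk, with autumn lowest, furthest past its peak.

The forecast gives autumn 16%, summer 7% and dusk 18%, with dusk ahead, in its words: “Dusk probably leads, but the call is uncertain”. The reckoning here differs from it on the leader and on autumn.

The flasks give dusk 14.7%, summer 11.0% and autumn 3.40%, so dusk leads, where the reckoning here put summer ahead.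

    starting material ⇌ open intermediate (K = 1.78, k = 0.0306 s⁻¹, Ea = 79.0 kJ mol⁻¹, ΔH = −33.0 kJ mol⁻¹)
    fresh partner → second intermediate (k = 0.00706 s⁻¹, Ea = 87.0 kJ mol⁻¹)
    open intermediate + second intermediate ⇌ target (K = 67.0 M⁻¹, k = 0.405 M⁻¹ s⁻¹, Ea = 68.0 kJ mol⁻¹, ΔH = −6.00 kJ mol⁻¹)
    2 second intermediate → homo product (k = 0.518 M⁻¹ s⁻¹, Ea = 51.0 kJ mol⁻¹)
    solid partner ⇌ fresh partner, rate k5*(cs5 - [fresh partner]) while solid is left; crystals form when [fresh partner] > cs5 (solubility = 9.60 mM, k = 0.0278 s⁻¹)
    (constants at 50 °C)

Autumn, at a fed fraction of 5.94, holds 0% of its solid partner at 6.00 min, with target at 8.31% then and 3.40% at the end. The neighbour repeats dusk with 0.029 M of starting material. Its feed time reckons to 11.8 min and its fed fraction to 1.02, against 1.74 for dusk, which places the asked time at the peak. Its target stands at 21.2%, more than the 14.7% of dusk, and 7.8% of its partner charge remains, solid or dissolved.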